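Slowness, the minutes one mM of substrate costs, is the quantity to read here: the time a flask takes is its slowness summed over the substrate it passes through.

| flask | substrate | enzyme | added ligand | remark | time |
|---|---|---|---|---|---|
| green | 4.2 mM | 2 µM | 10 µM | run made earlier |  |
| teal | 16 mM | 2 µM | 10 µM | run made earlier |  |
| cedar | 6.0 mM | 2.0 µM | 10 µM |  | 4.0 min |
| alder | 8.0 mM | 2.0 µM | 10 µM |  | 4.0 min |
| maple | 12 mM | 2.0 µM | 10 µM |  | 4.0 min |
| larch | 20 mM | 2.0 µM | 10 µM |  | 4.0 min |

- green (time / min: product / %): 0.333: 14.1; 0.500: 21.3; 0.833: 34.4; 1.33: 52.9; 2.50: 83.3; 4.00: 96.5
- teal (time / min: product / %): 0.250: 1.6; 0.833: 5.0; 1.33: 7.7; 2.00: 11.3; 3.00: 16.5; 4.00: 23.4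

(standard deviation of a reading: 0.3 percentage points)

* [product] at the end for cedar, alder, maple, larch, in this order
* the course of these numbers from the first flask to the last (rises all the way / rises, then falls / falls all the way / falls, then rises / hardly changes)

- "hardly changes" means that all values lie within two and a half points (for a concentration: within two and a half percent of the largest)

Green's tail gives the low end. Between 2.50 min and 4.00 min its readings are taken as a pseudo-first-order tail of the remaining substrate, and they read a time constant a = 0.960 min, so slowness there reads a/[substrate]. But teal needs a term that grows with substrate, so take slowness = a/[substrate] + a[substrate]/(m·m), lowest at [substrate] = m. Summed, this gives time = a·ln([start]/[end]) + a([start]·[start] − [end]·[end])/(2m·m). Teal's reading of 23.4% at 4.00 min then gives, as a reading too, the fastest concentration, m = 3.68 mM.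

Now add a little substrate to a flask, with the time held fixed. The flask gains that amount, but the rest of its run starts later, by the slowness at the start, and loses at the rate of its end. So [product] at the end climbs with the charge while the starting rate beats the end rate, and it tops out where the two are equal, which in this form of slowness is where [start]·[end] = m·m.

By this reckoning, reaching that balance takes alder 3.65 min, less than 4.0 min, so alder passes it and lies on the climbing side. Maple would need 7.32 min, more than 4.0 min, so maple lies on the falling side.

The forecast, reading “Both runs fit one picture: substrate inhibition”, gave 5.5 mM, 6.5 mM, 5.2 mM and 3 mM: rises, then falls.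

The flasks give 5.52 mM, 6.40 mM, 4.97 mM and 2.90 mM: rises, then falls.

    substrate + enzyme → product + enzyme, rate k1*[substrate]*[enzyme]/(1 + ([substrate]/Km1) + ([substrate]/Ksi1)^2) (28.6 mM, 3.83 mM, k = 16300 L mol⁻¹ s⁻¹)
    enzyme + added ligand ⇌ idle complex, settled at all times (K = 1.10 × 10⁵ L mol⁻¹)

The row turns at 8.2 mM, above alder's 8.0 mM. Alder ends with 19.9% of its substrate left and maple with 58.6%. So [start]·[end]/(m·m) stands at 0.940 in alder, on the climbing side, and at 6.22 in maple, on the falling side.

(Readings and results are calculated from invented constants; noise was put on by code.)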